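**Plan**
- Numbering: the carbobicycle of the target is numbered as in indene (C1, C2, C3, C3a, C4–C7, C7a); lactone C=O on C2, lactone O on C3, alkene C7=C7a, CH2O‑butanoate on C4, (S)‑1,3,3‑trimethylcyclohexyl on C7.
- Cuts, in retrosynthetic order: butanoate C–O; one carbon beyond the C4 carbinol carbon (C4–CH=CH2); C3a–C4 with allylic transposition (C7=C7a back to C7(OMe)–C7a=C3a), which opens the cyclohexene; C7a=C3a (metathesis), which opens the cyclopentene; C2–C3 and C3–O (ketene plus acrolein), which opens the lactone; C7–C7a (vinylcerium plus ketone); C5–C6 and C4=CH (alkylation, cross‑metathesis).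
- Forward: the trimethylcyclohexane comes from 3‑methylcyclohexenone, the chain is joined, then the rings arise in the order β‑lactone, cyclopentene, cyclohexene (last).
- Enabling feature: C7=C7a is allylic to C3a, so a C7‑oxygenated C7a=C3a cyclopentene ionises to an allyl cation that an allylsilane tethered through C6–C5 captures at C3a. Ring C3a–C4–C5–C6–C7–C7a thus closes at its least hindered bond, and the tetrasubstituted alkene beside the quaternary carbon arises by transposition.
- Stereochemistry: quaternary carbon from a catalytic asymmetric conjugate addition; C2 and C3 from a cinchona‑catalysed (2+2); C3a and C4 from the key step (substrate control); the C7 carbinol centre is uncontrolled and erased.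

Key step: step 14

Assumption: O‑trimethylsilylquinine is taken to give the (3R,4S) lactone in step 12, as the usual model for these catalysts predicts; the pseudoenantiomeric quinidine ether would be used otherwise.
Remark: 11 and 17–25 are carried as E/Z mixtures at the allylsilane (E drawn), and 17–25 as both epimers at the carbinol carbon (future C7), which becomes sp2 in step 14.

**Step 1**
Reactants: 1 3-methylcyclohex-2-en-1-one; 2 ethynyltrimethylsilane
Product: 4 (3S)-3-methyl-3-[1-(trimethylsilyl)ethenyl]cyclohexan-1-one, via vinylalane 3 (not isolated)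
Conditions: 2, iBu2AlH, hexane/THF, 55 °C; then 1, CuCl2·2H2O (5 mol %), chiral sulfonate-bearing imidazolinium salt (carbene precursor, 5 mol %), THF, −30 °C
Reagents that add atoms: none
Why: α‑selective hydroalumination of the silylalkyne followed by copper–carbene‑catalysed enantioselective conjugate addition of the α‑silyl vinylalane to a β‑substituted cyclic enone, a reaction type established for this enone; the ligand enantiomer is chosen to give the S quaternary centre.

**Step 2**
Reactants: 4 (3S)-3-methyl-3-[1-(trimethylsilyl)ethenyl]cyclohexan-1-one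
Product: 5 trimethyl{1-[(1S)-1,3,3-trimethylcyclohexyl]ethenyl}silane
Conditions: Me2Zn, TiCl4, CH2Cl2, −30 → 0 °C
Reagents that add atoms: dimethylzinc, C[Zn]C (two methyl groups, delivered as Me2TiCl2)
Why: titanium‑mediated geminal dimethylation (methyl addition, ionisation of the tertiary titanium alkoxide, second methyl transfer) turns the carbonyl carbon into C3 of the cyclohexane; the quaternary centre is untouched and the vinylsilane cannot reach the cation without forming a four‑membered ring.

**Step 3**
Reactants: 5 trimethyl{1-[(1S)-1,3,3-trimethylcyclohexyl]ethenyl}silane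
Product: 7 1-[(1S)-1,3,3-trimethylcyclohexyl]ethan-1-one, via epoxysilane 6 (not isolated)
Conditions: mCPBA, NaHCO3, CH2Cl2, 0 °C → rt; then H2SO4, MeOH/H2O, 60 °C
Reagents that add atoms: mCPBA, O=C(OO)c1cccc(Cl)c1 (oxygen of 6); water, O (carbonyl oxygen of 7)
Why: epoxidation of the vinylsilane, acid‑mediated opening and Peterson‑type loss of trimethylsilanol give the enol of the methyl ketone, so the α‑silylvinyl group serves as an acetyl equivalent; no stereocentre is involved.

**Step 4**
Reactants: 7 1-[(1S)-1,3,3-trimethylcyclohexyl]ethan-1-one; 8 3-bromoprop-1-ene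
Product: 9 1-[(1S)-1,3,3-trimethylcyclohexyl]pent-4-en-1-one
Conditions: LiN(iPr)2, THF, −78 °C; then 8, DMPU, −78 → 0 °C
Reagents that add atoms: none
Why: only the methyl group can be enolised, and SN2 allylation of the lithium enolate installs C5 and C4.

**Step 5**
Reactants: 9 1-[(1S)-1,3,3-trimethylcyclohexyl]pent-4-en-1-one; 10 allyltrimethylsilane
Product: 11 (4E)-1-[(1S)-1,3,3-trimethylcyclohexyl]-6-(trimethylsilyl)hex-4-en-1-one
Conditions: second-generation Grubbs catalyst (3 mol %), 10 (3 equiv), CH2Cl2, 40 °C
Reagents that add atoms: none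
Why: olefin cross‑metathesis of two unhindered terminal alkenes with the cheap partner in excess installs the allylsilane terminator; its geometry is irrelevant to step 14.

**Step 6**
Reactants: 12 5-hydroxypentan-2-one
Product: 13 5-[(tert-butyldimethylsilyl)oxy]pentan-2-one
Conditions: TBSCl, imidazole, CH2Cl2, 0 °C → rt
Reagents that add atoms: tert-butyldimethylsilyl chloride, CC(C)(C)[Si](C)(C)Cl
Why: standard silylation of the primary alcohol of the open hydroxy ketone form.

**Step 7**
Reactants: 13 5-[(tert-butyldimethylsilyl)oxy]pentan-2-one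
Product: 14 N'-{5-[(tert-butyldimethylsilyl)oxy]pentan-2-ylidene}-2,4,6-triisopropylbenzenesulfonohydrazide
Conditions: 2,4,6-triisopropylbenzenesulfonohydrazide, THF, 4 Å molecular sieves, rt
Reagents that add atoms: 2,4,6-triisopropylbenzenesulfonohydrazide, CC(C)c1cc(C(C)C)c(S(=O)(=O)NN)c(C(C)C)c1
Why: acid‑free hydrazone condensation, which leaves the silyl ether intact.

**Step 8**
Reactants: 14 the hydrazone of step 7; 11 (4E)-1-[(1S)-1,3,3-trimethylcyclohexyl]-6-(trimethylsilyl)hex-4-en-1-one
Product: 17 (8E)-1-[(tert-butyldimethylsilyl)oxy]-4-methylidene-5-[(1S)-1,3,3-trimethylcyclohexyl]-10-(trimethylsilyl)dec-8-en-5-ol (both C5 epimers), via vinyllithium 15 (not isolated), via vinylcerium dichloride 16 (not isolated)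
Conditions: 14, n-BuLi (2.1 equiv), THF, −78 → 0 °C; CeCl3, −78 °C; then 11, −78 → −40 °C; aqueous NH4Cl
Reagents that add atoms: none
Why: the Shapiro reaction (dianion at the methyl group, loss of sulfinate and N2) gives the 2‑metallated 1‑alkene, and the organocerium reagent adds 1,2 to the hindered, enolisable ketone without deprotonating it; the new carbinol centre forms without control, which is acceptable because it becomes sp2 in step 14.

**Step 9**
Reactants: 17 the tertiary alcohol of step 8
Product: 18 tert-butyl{[(8E)-5-methoxy-4-methylidene-5-[(1S)-1,3,3-trimethylcyclohexyl]-10-(trimethylsilyl)dec-8-en-1-yl]oxy}dimethylsilane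
Conditions: KH, MeI, THF, 0 °C → rt
Reagents that add atoms: iodomethane, CI
Why: Williamson etherification of the potassium alkoxide; the methyl ether prevents δ‑lactone formation when the acid is activated in step 12 and is the leaving group of step 14.

**Step 10**
Reactants: 18 the methyl ether of step 9
Product: 19 (8E)-5-methoxy-4-methylidene-5-[(1S)-1,3,3-trimethylcyclohexyl]-10-(trimethylsilyl)dec-8-en-1-ol
Conditions: Bu4NF, THF, 0 °C → rt
Reagents that add atoms: none
Why: fluoride cleaves the primary silyl ether, while the allylsilane and the tertiary allylic ether should be inert at this temperature.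

**Step 11**
Reactants: 19 the primary alcohol of step 10
Product: 21 (8E)-5-methoxy-4-methylidene-5-[(1S)-1,3,3-trimethylcyclohexyl]-10-(trimethylsilyl)dec-8-enoic acid, via aldehyde 20 (not isolated)
Conditions: TEMPO (20 mol %), PhI(OAc)2, MeCN/pH 7 buffer, rt
Reagents that add atoms: water, O
Why: oxoammonium oxidation of the primary alcohol through the aldehyde hydrate to the acid under near‑neutral conditions that spare the acid‑labile tertiary allylic ether.

**Step 12**
Reactants: 21 the acid of step 11; 22 prop-2-enal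
Product: 24 (3R,4S)-4-ethenyl-3-{(6E)-3-methoxy-2-methylidene-3-[(1S)-1,3,3-trimethylcyclohexyl]-8-(trimethylsilyl)oct-6-en-1-yl}oxetan-2-one, via acid chloride 23 (not isolated)
Conditions: 1-chloro-N,N,2-trimethylprop-1-en-1-amine, CH2Cl2, 0 °C; then slow addition to 22, O-trimethylsilylquinine (10 mol %), LiClO4, iPr2NEt, CH2Cl2/Et2O, −78 °C
Reagents that add atoms: none
Why: cinchona‑alkaloid and lithium co‑catalysed ketene–aldehyde (2+2) cyclocondensation (Wynberg type), in which the chiral ammonium enolate of the ketene adds to the lithium‑activated aldehyde through a closed transition state and lactonises; this gives the cis‑3,4‑disubstituted β‑lactone with both centres (future C2 and C3) set by the catalyst, independently of the remote centres.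

**Step 13**
Reactants: 24 the β-lactone of step 12
Product: 25 (1R,5S)-3-{(4E)-1-methoxy-1-[(1S)-1,3,3-trimethylcyclohexyl]-6-(trimethylsilyl)hex-4-en-1-yl}-6-oxabicyclo[3.2.0]hept-3-en-7-one
Conditions: second-generation Hoveyda–Grubbs catalyst (10 mol %), toluene, 70 °C
Reagents that add atoms: none
Why: ring‑closing metathesis between the vinyl group and the 1,1‑disubstituted alkene, held cis on the oxetanone, closes the cyclopentene (C7a=C3a); the internal allylsilane alkene and the lactone are spectators.

**Step 14**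
Reactants: 25 the bicyclic allylic β-lactone of step 13
Product: 26 β-lactone of (2R,3S,3aR,4R)-4-ethenyl-3-hydroxy-7-[(1S)-1,3,3-trimethylcyclohexyl]-2,3,3a,4,5,6-hexahydro-1H-indene-2-carboxylic acid
Conditions: TMSOTf (20 mol %), 2,6-di-tert-butyl-4-methylpyridine (30 mol %), CH2Cl2, −78 °C
Reagents that add atoms: none
Why: Silylation of the methoxy group by TMSOTf and loss of MeOSiMe3 give the allyl cation C7–C7a–C3a from either C7 epimer, and the γ‑carbon of the tethered allylsilane (future C4) bonds to the ring terminus C3a with loss of the silyl group, which regenerates TMSOTf. The closest known type is the biomimetic cation–olefin cyclisation with a tertiary allylic initiator and an allylsilane terminator (intramolecular Hosomi–Sakurai allylation, linalyl‑to‑terpinyl mode). The six‑membered ring C3a–C4–C5–C6–C7–C7a closes endo with respect to the allyl cation (all three allyl carbons become ring members and the double bond moves to C7=C7a) and exo with respect to the allylsilane (its double bond ends as the C4 vinyl group). C3a is set by attack on the convex face of the bicyclo[3.2.0]heptene, anti to the C3–O bond of the lactone, and C4 by an open, chair‑like transition state in which the CH=CH–CH2Si arm is pseudo‑equatorial and points away from the cyclopentene, which places the vinyl group trans to the C3a–C3 bond. The step needs chemoselective ionisation of the tertiary allylic ether beside the allylic lactone C–O bond, which the more basic tertiary ether oxygen, catalytic TMSOTf, the hindered pyridine buffer and −78 °C should secure. Bond formation at C7 is excluded (four‑membered ring), so the tetrasubstituted alkene arises by transposition without joining two hindered carbons.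

**Step 15**
Reactants: 26 the vinyl tricycle of step 14
Product: 28 β-lactone of (2R,3S,3aR,4S)-3-hydroxy-4-(hydroxymethyl)-7-[(1S)-1,3,3-trimethylcyclohexyl]-2,3,3a,4,5,6-hexahydro-1H-indene-2-carboxylic acid, via aldehyde 27 (not isolated)
Conditions: K2OsO4·2H2O (2 mol %), NaIO4, 2,6-lutidine, dioxane/H2O, rt; then NaBH4, 0 °C
Reagents that add atoms: sodium periodate, [Na+].[O-]I(=O)(=O)=O (oxygen)
Why: Lemieux–Johnson cleavage, in which osmylation should select the monosubstituted alkene over the tetrasubstituted alkene beside the quaternary carbon, followed by borohydride reduction of the aldehyde, which is far faster than attack on the lactone at 0 °C; C4 keeps its equatorial configuration.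

**Step 16**
Reactants: 28 the primary alcohol of step 15; 29 butanoyl chloride
Product: 30 target
Conditions: pyridine, CH2Cl2, 0 °C
Reagents that add atoms: none
Why: O‑acylation of the primary alcohol under weakly basic, non‑nucleophilic conditions that a β‑lactone tolerates; translactonisation is not expected because C4 and the lactone carbonyl are trans‑disposed across the cyclopentane.

**Compound list**
1 | 3-methylcyclohex-2-en-1-one | CC1=CC(=O)CCC1 | starting material
2 | ethynyltrimethylsilane | C#C[Si](C)(C)C | starting material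
3 | diisobutyl[1-(trimethylsilyl)ethenyl]alane (not isolated) | C=C([Si](C)(C)C)[Al](CC(C)C)CC(C)C | intermediate
4 | (3S)-3-methyl-3-[1-(trimethylsilyl)ethenyl]cyclohexan-1-one | C=C([Si](C)(C)C)[C@@]1(C)CCCC(=O)C1 | intermediate
5 | trimethyl{1-[(1S)-1,3,3-trimethylcyclohexyl]ethenyl}silane | C=C([Si](C)(C)C)[C@@]1(C)CCCC(C)(C)C1 | intermediate
6 | trimethyl{2-[(1S)-1,3,3-trimethylcyclohexyl]oxiran-2-yl}silane, both oxirane epimers (not isolated) | C[Si](C)(C)C1(CO1)[C@@]2(C)CCCC(C)(C)C2 | intermediate
7 | 1-[(1S)-1,3,3-trimethylcyclohexyl]ethan-1-one | CC(=O)[C@@]1(C)CCCC(C)(C)C1 | intermediate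
8 | 3-bromoprop-1-ene (allyl bromide) | C=CCBr | starting material
9 | 1-[(1S)-1,3,3-trimethylcyclohexyl]pent-4-en-1-one | C=CCCC(=O)[C@@]1(C)CCCC(C)(C)C1 | intermediate
10 | allyltrimethylsilane | C=CC[Si](C)(C)C | starting material
11 | (4E)-1-[(1S)-1,3,3-trimethylcyclohexyl]-6-(trimethylsilyl)hex-4-en-1-one | C[Si](C)(C)C/C=C/CCC(=O)[C@@]1(C)CCCC(C)(C)C1 | intermediate
12 | 5-hydroxypentan-2-one | CC(=O)CCCO | starting material
13 | 5-[(tert-butyldimethylsilyl)oxy]pentan-2-one | CC(=O)CCCO[Si](C)(C)C(C)(C)C | intermediate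
14 | N'-{5-[(tert-butyldimethylsilyl)oxy]pentan-2-ylidene}-2,4,6-triisopropylbenzenesulfonohydrazide | CC(CCCO[Si](C)(C)C(C)(C)C)=NNS(=O)(=O)c1c(C(C)C)cc(C(C)C)cc1C(C)C | intermediate
15 | {5-[(tert-butyldimethylsilyl)oxy]pent-1-en-2-yl}lithium (not isolated) | [Li]C(=C)CCCO[Si](C)(C)C(C)(C)C | intermediate
16 | dichloro{5-[(tert-butyldimethylsilyl)oxy]pent-1-en-2-yl}cerium (not isolated) | C=C(CCCO[Si](C)(C)C(C)(C)C)[Ce](Cl)Cl | intermediate
17 | (8E)-1-[(tert-butyldimethylsilyl)oxy]-4-methylidene-5-[(1S)-1,3,3-trimethylcyclohexyl]-10-(trimethylsilyl)dec-8-en-5-ol, both C5 epimers | C=C(CCCO[Si](C)(C)C(C)(C)C)C(O)(CC/C=C/C[Si](C)(C)C)[C@@]1(C)CCCC(C)(C)C1 | intermediate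
18 | methyl ether of 17 (5-methoxy) | C=C(CCCO[Si](C)(C)C(C)(C)C)C(OC)(CC/C=C/C[Si](C)(C)C)[C@@]1(C)CCCC(C)(C)C1 | intermediate
19 | (8E)-5-methoxy-4-methylidene-5-[(1S)-1,3,3-trimethylcyclohexyl]-10-(trimethylsilyl)dec-8-en-1-ol | C=C(CCCO)C(OC)(CC/C=C/C[Si](C)(C)C)[C@@]1(C)CCCC(C)(C)C1 | intermediate
20 | the corresponding dec-8-enal (not isolated) | C=C(CCC=O)C(OC)(CC/C=C/C[Si](C)(C)C)[C@@]1(C)CCCC(C)(C)C1 | intermediate
21 | (8E)-5-methoxy-4-methylidene-5-[(1S)-1,3,3-trimethylcyclohexyl]-10-(trimethylsilyl)dec-8-enoic acid | C=C(CCC(=O)O)C(OC)(CC/C=C/C[Si](C)(C)C)[C@@]1(C)CCCC(C)(C)C1 | intermediate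
22 | prop-2-enal (acrolein) | C=CC=O | starting material
23 | acid chloride of 21 (not isolated) | C=C(CCC(=O)Cl)C(OC)(CC/C=C/C[Si](C)(C)C)[C@@]1(C)CCCC(C)(C)C1 | intermediate
24 | (3R,4S)-4-ethenyl-3-{(6E)-3-methoxy-2-methylidene-3-[(1S)-1,3,3-trimethylcyclohexyl]-8-(trimethylsilyl)oct-6-en-1-yl}oxetan-2-one | C=C[C@@H]1OC(=O)[C@@H]1CC(=C)C(OC)(CC/C=C/C[Si](C)(C)C)[C@@]2(C)CCCC(C)(C)C2 | intermediate
25 | (1R,5S)-3-{(4E)-1-methoxy-1-[(1S)-1,3,3-trimethylcyclohexyl]-6-(trimethylsilyl)hex-4-en-1-yl}-6-oxabicyclo[3.2.0]hept-3-en-7-one | COC(CC/C=C/C[Si](C)(C)C)(C1=C[C@@H]2OC(=O)[C@@H]2C1)[C@@]3(C)CCCC(C)(C)C3 | intermediate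
26 | β-lactone of (2R,3S,3aR,4R)-4-ethenyl-3-hydroxy-7-[(1S)-1,3,3-trimethylcyclohexyl]-2,3,3a,4,5,6-hexahydro-1H-indene-2-carboxylic acid (vinyl trans to C3a–C3, cis to H-3a) | C=C[C@H]1CCC([C@@]2(C)CCCC(C)(C)C2)=C2C[C@H]3C(=O)O[C@H]3[C@@H]21 | intermediate
27 | the corresponding C4 carbaldehyde, (4S) (not isolated) | O=C[C@H]1CCC([C@@]2(C)CCCC(C)(C)C2)=C2C[C@H]3C(=O)O[C@H]3[C@@H]21 | intermediate
28 | the corresponding C4 hydroxymethyl compound, (2R,3S,3aR,4S) | OC[C@H]1CCC([C@@]2(C)CCCC(C)(C)C2)=C2C[C@H]3C(=O)O[C@H]3[C@@H]21 | intermediate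
29 | butanoyl chloride | CCCC(=O)Cl | starting material
30 | target, (2R,3S,3aR,4S), cyclohexyl (1S) | CCCC(=O)OC[C@H]1CCC([C@@]2(C)CCCC(C)(C)C2)=C2C[C@H]3C(=O)O[C@H]3[C@@H]21 | target

**Step count and risks**
Total: 16 steps. Longest linear sequence: 14 steps (1–5 and 8–16).

Step 12. Conjugate addition and oligomerisation of acrolein under amine catalysis, or dimerisation of the ketene, may outrun the (2+2) event and erode the cis selectivity. Fallback (auxiliary‑controlled aldol instead of catalytic cycloaddition): the line leaves at acid 21. Pivaloyl chloride/Et3N and the lithium salt of (R)-4-benzyloxazolidin-2-one give imide F1. An Evans syn aldol reaction (Bu2BOTf, iPr2NEt, acrolein, −78 °C) gives aldol adduct F2. LiOH/H2O2 removes the auxiliary to give β‑hydroxy acid F3, and carboxyl activation (TsCl, pyridine, 0 °C) closes the cis β‑lactone with retention at both centres, rejoining the route at 24.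

Step 13. Metallacycle formation at the crowded 1,1‑disubstituted alkene may be slow, and the strain of the forming bicyclo[3.2.0]heptene adds to this, so that catalyst decay and intermolecular metathesis take over. Fallback (ring closure before lactonisation, on an unstrained substrate): the line leaves at 21 and passes through F1 and F2 as above. Ring‑closing metathesis of the open‑chain aldol adduct F2 with its free allylic hydroxyl gives cyclopentenol imide F4, LiOH/H2O2 gives hydroxy acid F5, and TsCl/pyridine closes the lactone, rejoining the route at 25.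

Step 14. Heterolysis of the allylic lactone C3–O bond, or proton loss from the allyl cation, may outrun carbon–carbon bond formation, and a synclinal transition state would erode the C4 selectivity. Fallback (the order of the last two ring closures is exchanged, so the cation forms on a substrate without a strained ring, at the price of closing the lactone after the carbocycle): the line leaves at 21 and reaches cyclopentenol imide F4 as above. Et3SiCl/imidazole gives triethylsilyl ether F6. The same TMSOTf‑catalysed allylsilane closure, now directed by the C3 silyloxy group, gives tricyclic imide F7. LiOH/H2O2 gives acid F8, dilute HF in MeCN gives hydroxy acid F9, and TsCl/pyridine closes the cis β‑lactone, rejoining the route at 26.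

**Further compounds**
F1 | step 12 | (4R)-4-benzyl-3-acyl-oxazolidin-2-one of acid 21 | O=C1OC[C@@H](Cc2ccccc2)N1C(=O)CCC(=C)C(OC)(CC/C=C/C[Si](C)(C)C)[C@@]3(C)CCCC(C)(C)C3
F2 | step 12 | (2R,3S) syn aldol adduct of F1 with acrolein | O=C1OC[C@@H](Cc2ccccc2)N1C(=O)[C@H](CC(=C)C(OC)(CC/C=C/C[Si](C)(C)C)[C@@]3(C)CCCC(C)(C)C3)[C@@H](O)C=C
F3 | step 12 | (2R,3S)-3-hydroxy-2-substituted pent-4-enoic acid (seco acid of 24) | OC(=O)[C@H](CC(=C)C(OC)(CC/C=C/C[Si](C)(C)C)[C@@]1(C)CCCC(C)(C)C1)[C@@H](O)C=C
F4 | step 13 | cyclopentenol imide (cis-2-hydroxycyclopent-3-ene-1-carbonyl oxazolidinone, side chain at C4 of the ring) | O=C1OC[C@@H](Cc2ccccc2)N1C(=O)[C@@H]2CC(C(OC)(CC/C=C/C[Si](C)(C)C)[C@@]3(C)CCCC(C)(C)C3)=C[C@@H]2O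
F5 | step 13 | cis-2-hydroxycyclopent-3-ene-1-carboxylic acid (seco acid of 25) | OC(=O)[C@@H]1CC(C(OC)(CC/C=C/C[Si](C)(C)C)[C@@]2(C)CCCC(C)(C)C2)=C[C@@H]1O
F6 | step 14 | triethylsilyl ether of F4 | O=C1OC[C@@H](Cc2ccccc2)N1C(=O)[C@@H]2CC(C(OC)(CC/C=C/C[Si](C)(C)C)[C@@]3(C)CCCC(C)(C)C3)=C[C@@H]2O[Si](CC)(CC)CC
F7 | step 14 | cyclised hexahydroindene imide (4-ethenyl, 3-triethylsilyloxy, 2-acyl oxazolidinone) | C=C[C@H]1CCC([C@@]2(C)CCCC(C)(C)C2)=C2C[C@@H](C(=O)N3C(=O)OC[C@H]3Cc3ccccc3)[C@@H](O[Si](CC)(CC)CC)[C@@H]21
F8 | step 14 | the corresponding 3-triethylsilyloxy carboxylic acid | C=C[C@H]1CCC([C@@]2(C)CCCC(C)(C)C2)=C2C[C@@H](C(=O)O)[C@@H](O[Si](CC)(CC)CC)[C@@H]21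
F9 | step 14 | (2R,3S,3aR,4R)-4-ethenyl-3-hydroxy-7-[(1S)-1,3,3-trimethylcyclohexyl]-2,3,3a,4,5,6-hexahydro-1H-indene-2-carboxylic acid (seco acid of 26) | C=C[C@H]1CCC([C@@]2(C)CCCC(C)(C)C2)=C2C[C@@H](C(=O)O)[C@@H](O)[C@@H]21
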